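What does more free catalyst, or a doubled reagent charge, do to the rate of making product at 50% conversion? I reckon it from one number: the share of the catalyst that has stopped working.

in all of them: starting material 0.0050 M

| flask | reagent | free catalyst | remark |
|---|---|---|---|
| east | 5.5 mM | 6.5 µM | the very flask that is asked about, followed so far |
| south | 5.5 mM | 4.4 µM | run made earlier |
| flask | 5.50 mM | 6.5 µM |  |

| run | time / min | product / % |
|---|---|---|
| east | 0.667 | 16.9 |
| east | 1.33 | 37.9 |
| east | 2.00 | 51.5 |
| east | 2.50 | 60.3 |
| south | 0.500 | 6.4 |
| south | 1.00 | 16.9 |
| south | 2.50 | 42.4 |
| south | 6.00 | 71.8 |

(standard deviation of a reading: 0.5 percentage points)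

- factor on the rate of making product when 50% of the starting material are converted if reagent is charged twice over
- factor on the rate when 50% of the starting material are converted if free catalyst is charged at 60 µM instead

- what has left starting material counts as converted, also if it is not yet product
- no earlier run changes the charge of reagent; that part of a forecast is a guess

1. East reaches 16.9% product at 0.667 min, and south reaches 16.9% at 1.00 min. These times stand 1.50 to one and the catalyst charges 1.48 to one, so I assume that at equal product the rate follows the free catalyst present.
2. South reaches 42.4% at 2.50 min. East, interpolated, reaches that level at 1.55 min. Over this stretch east is faster by 1.70, more than its charge ratio.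
3. I let both runs lose the same amount of catalyst (deactivation). The ratio of what stays free then matches that factor if the loss is 21.2% of the east charge, the lost share, a reading from these runs.
4. If a charge of 60 µM loses that same amount, the catalyst factor is 11.5.
5. One number is not enough: no earlier run changes reagent, so the lost share gives me no reagent factor.

The forecast gives 6.8 and 1.05, and says of the gap between the runs “or some catalyst is being scavenged”. My catalyst factor is higher than its value.

    reagent + free catalyst + intermediate → free catalyst + product (k = 8.70 × 10⁵ M⁻² s⁻¹)
    starting material + free catalyst → spent catalyst (k = 1.00 M⁻¹ s⁻¹)
    starting material + free catalyst → free catalyst + intermediate (k = 2300 M⁻¹ s⁻¹)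

The flask gives 10.9 for the catalyst and 1.26 for the reagent. The catalyst factor is larger than the charge ratio 9.23, and at 50% conversion 16.7% of the catalyst in this flask is spent catalyst. Taken as an equal amount in the south run, the lost share of the east charge is 31.4% of the south charge, so I reckon that 68.6% of that charge stays free catalyst.

(The data stem from a simulated flask from invented constants; scatter was added.)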